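**Retrosynthetic overview**
1. The target is a trans-3,4-dibenzyl-γ-butyrolactone (its only ring) whose central guaiacyl ring carries, ortho to the phenol, an (S)-CH(CH2OH)–C(=O)Ar arm.
2. Key disconnection, a formal (3+2) annulation: lactone bonds C3–C4 and O1–C5 are formed together from an arylmethyl(chloro)ketene (atoms C3, C2, O1) and an enantiopure (Z)-alkenyl p-tolyl sulfoxide (atoms C4, C5); chlorine and the tolylthio group are traceless activators.
3. Enabling feature: in the lactone ring C5 is an unsubstituted O–CH2 and C4 is a CH that bears only a benzyl group, so C4–C5 maps onto the β/α carbons of a vinyl sulfoxide and C3–C2(=O)–O1 onto a ketene; the sulfur stereocentre (bought as menthyl sulfinate) is relayed to C4 and from C4 to C3 (trans, by equilibration).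
4. The remote stereocentre is set earlier by an Evans syn-aldol of an arylacetyl imide with O-benzylvanillin and carried as a 1,3-dioxane acetonide; the epimerizable aryl ketone is unveiled only in the penultimate step.
5. Ring order: temporary 1,3-dioxane (step 8), lactone (step 15), dioxane opened again (step 17).

Key step: step 15

**Remarks and assumptions**
- Abbreviations used in names: BnG = 4-(benzyloxy)-3-methoxyphenyl; DX = (4R,5S)-4-(BnG)-2,2-dimethyl-1,3-dioxan-5-yl; Ar′ = 4-(benzyloxy)-3-methoxy-5-DX-phenyl. The SMILES give every structure in full.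
- Assumption on the chemistry: the sense of sulfur-to-carbon chirality transfer in step 15 is taken from the accepted model for this reaction type (S–O bond perpendicular to the alkene, tolyl group turned away from the alkene, sulfur lone pair eclipsing C=C). Should experiment show the opposite sense, the enantiomeric (1S,2R,5S)-menthyl (R)-p-toluenesulfinate would be used in step 10 and nothing else changes.
- The CH(CH2OH)–C(=O)Ar centre next to a free ortho-phenol is labile to base (enolization, retro-aldol) and to acid (cyclodehydration to a benzofuran). The ketone is therefore made in step 18 and the last step is neutral.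
- Acid 24 is racemic on purpose: its stereocentre becomes the sp2 ketene carbon.

**Route**

Step 1
Reactants: 1 methyl (4-hydroxy-3-methoxyphenyl)acetate (methyl homovanillate)
Product: 2 methyl [4-(allyloxy)-3-methoxyphenyl]acetate
Conditions: allyl bromide, K2CO3, acetone, reflux
Reagents that add atoms: allyl bromide, C=CCBr
Why: Williamson O-alkylation of the phenoxide; carbonate does not deprotonate the ester α-position.

Step 2
Reactants: 2 methyl [4-(allyloxy)-3-methoxyphenyl]acetate
Product: 3 methyl (3-allyl-4-hydroxy-5-methoxyphenyl)acetate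
Conditions: N,N-diethylaniline, 195 °C, sealed tube
Reagents that add atoms: none
Why: Aromatic Claisen rearrangement; only one ortho position is free, so the allyl group should arrive there and tautomerization restores the phenol.

Step 3
Reactants: 3 methyl (3-allyl-4-hydroxy-5-methoxyphenyl)acetate
Product: 4 methyl [3-allyl-4-(benzyloxy)-5-methoxyphenyl]acetate
Conditions: BnBr, K2CO3, DMF, 50 °C
Reagents that add atoms: benzyl bromide, BrCc1ccccc1
Why: Williamson etherification protects the phenol as a benzyl ether that survives every later step and is removed by neutral hydrogenolysis at the end.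

Step 4
Reactants: 4 methyl [3-allyl-4-(benzyloxy)-5-methoxyphenyl]acetate
Product: 6 [2-(benzyloxy)-3-methoxy-5-(2-methoxy-2-oxoethyl)phenyl]acetic acid, via aldehyde 5 (not isolated)
Conditions: OsO4 (2 mol %), NaIO4, 2,6-lutidine, dioxane/H2O, rt; crude aldehyde, then NaClO2, NaH2PO4, 2-methyl-2-butene, t-BuOH/H2O, 0 °C
Reagents that add atoms: sodium periodate with catalytic osmium tetroxide (aldehyde oxygen), [Na+].[O-]I(=O)(=O)=O and O=[Os](=O)(=O)=O; sodium chlorite (acid oxygen), [Na+].[O-]Cl=O
Why: Lemieux–Johnson cleavage of the terminal alkene followed by Pinnick oxidation of the sensitive arylacetaldehyde without purification; the chlorine scavenger protects the electron-rich ring.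

Step 5
Reactants: 6 [2-(benzyloxy)-3-methoxy-5-(2-methoxy-2-oxoethyl)phenyl]acetic acid; 7 (R)-4-benzyl-1,3-oxazolidin-2-one
Product: 9 methyl [4-(benzyloxy)-3-methoxy-5-{2-[(4R)-4-benzyl-2-oxo-1,3-oxazolidin-3-yl]-2-oxoethyl}phenyl]acetate, via mixed pivalic anhydride 8 (not isolated)
Conditions: PivCl, Et3N, THF, −20 °C; then LiCl, 7, −20 °C to rt
Reagents that add atoms: none
Why: N-acylation of the Evans auxiliary through the mixed anhydride; only the free acid is activated and the methyl ester is untouched.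

Step 6
Reactants: 9 the N-arylacetyl oxazolidinone; 10 4-(benzyloxy)-3-methoxybenzaldehyde (O-benzylvanillin)
Product: 12 (4R)-4-benzyl-3-{(2R,3R)-2-[2-(benzyloxy)-3-methoxy-5-(2-methoxy-2-oxoethyl)phenyl]-3-(BnG)-3-hydroxypropanoyl}-1,3-oxazolidin-2-one, via boron enolate 11 (not isolated)
Conditions: n-Bu2BOTf, i-Pr2NEt, CH2Cl2, 0 °C; then 10, −78 to 0 °C; then pH 7 buffer, MeOH, 30% H2O2, 0 °C
Reagents that add atoms: none
Why: Evans syn-aldol reaction through the (Z)-boron enolate and a Zimmerman–Traxler transition state; the (R)-benzyl auxiliary sets the aryl-bearing carbon as (2R) in the imide, which is the future (S)-CH(CH2OH) centre of the target, while the carbinol centre set at the same time is oxidized later.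

Step 7
Reactants: 12 the syn-aldol imide
Product: 13 (1R,2S)-2-[2-(benzyloxy)-5-(2-hydroxyethyl)-3-methoxyphenyl]-1-(BnG)propane-1,3-diol
Conditions: LiBH4 (excess), MeOH (2 equiv), THF, 0 °C to rt
Reagents that add atoms: none
Why: Lithium borohydride cleaves the auxiliary reductively and reduces the methyl ester; the centre α to the acyl group is not enolized and the oxazolidinone is recovered.

Step 8
Reactants: 13 the triol
Product: 14 2-[4-(benzyloxy)-3-methoxy-5-DX-phenyl]ethanol
Conditions: 2,2-dimethoxypropane, PPTS (cat.), acetone, rt; then MeOH, rt, to cleave any mixed ketal on the primary alcohol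
Reagents that add atoms: 2,2-dimethoxypropane, COC(C)(C)OC
Why: Acetonide formation; only the 1,3-diol can close a six-membered 1,3-dioxane, which leaves the 2-arylethanol free.

Step 9
Reactants: 14 the acetonide alcohol
Product: 16 2-(benzyloxy)-1-DX-3-methoxy-5-(prop-2-yn-1-yl)benzene, via aldehyde 15 (not isolated)
Conditions: Dess–Martin periodinane, pyridine, CH2Cl2, 0 °C to rt; crude aldehyde, then dimethyl (1-diazo-2-oxopropyl)phosphonate, K2CO3, MeOH, 0 °C to rt
Reagents that add atoms: dimethyl (1-diazo-2-oxopropyl)phosphonate, COP(=O)(OC)C(=[N+]=[N-])C(C)=O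
Why: Dess–Martin oxidation gives the arylacetaldehyde, which is homologated at once by the Ohira–Bestmann variant of the Seyferth–Gilbert reaction under carbonate conditions mild enough to limit propargyl-to-allene isomerization.

Step 10
Reactants: 16 the terminal alkyne; 17 (1R,2S,5R)-(−)-menthyl (S)-p-toluenesulfinate
Product: 19 2-(benzyloxy)-1-DX-3-methoxy-5-[3-(p-tolylsulfinyl)prop-2-yn-1-yl]benzene with (S) configuration at sulfur, via alkynylmagnesium bromide 18 (not isolated)
Conditions: EtMgBr (1.0 equiv), THF, 0 °C to rt; then added to 17 in toluene, −20 °C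
Reagents that add atoms: none
Why: Andersen sulfoxide synthesis; the acetylide displaces menthoxide at sulfur with inversion, so the sulfur stereocentre is bought from the chiral pool (the descriptor stays S only because alkynyl outranks tolyl).

Step 11
Reactants: 19 the alkynyl sulfoxide
Product: 20 2-(benzyloxy)-1-DX-3-methoxy-5-[(Z)-3-(p-tolylsulfinyl)prop-2-en-1-yl]benzene with (R) configuration at sulfur
Conditions: H2 (1 atm), RhCl(PPh3)3 (cat.), benzene/EtOH, rt
Reagents that add atoms: none
Why: Syn addition of one equivalent of H2 with Wilkinson's catalyst should stop at the (Z)-alkenyl sulfoxide without touching the sulfur stereocentre or the benzyl ethers (the descriptor changes to R only because alkenyl ranks below tolyl).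

Step 12
Reactants: 21 3-(4-hydroxy-3-methoxyphenyl)propanoic acid (dihydroferulic acid)
Product: 22 3-[4-(benzyloxy)-3-methoxyphenyl]propanoic acid
Conditions: BnBr (1.1 equiv), NaOH (2.2 equiv), EtOH/H2O, reflux; then aq. HCl
Reagents that add atoms: benzyl bromide, BrCc1ccccc1
Why: Williamson etherification of the phenoxide in a protic medium, where the carboxylate is a poor nucleophile and any benzyl ester formed is saponified by the excess hydroxide.

Step 13
Reactants: 22 3-[4-(benzyloxy)-3-methoxyphenyl]propanoic acid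
Product: 24 (±)-3-[4-(benzyloxy)-3-methoxyphenyl]-2-chloropropanoic acid, via dilithium enediolate 23 (not isolated)
Conditions: LDA (2.2 equiv), THF, −78 to 0 °C; then CCl4, −78 °C; then aq. HCl
Reagents that add atoms: carbon tetrachloride, ClC(Cl)(Cl)Cl
Why: α-Chlorination of a carboxylic acid dianion by positive-chlorine transfer from CCl4; it installs the activating chlorine that turns the acid into a chloroketene precursor.

Step 14
Reactants: 24 the α-chloro acid
Product: 25 (±)-3-[4-(benzyloxy)-3-methoxyphenyl]-2-chloropropanoyl chloride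
Conditions: (COCl)2, DMF (cat.), CH2Cl2, 0 °C to rt; evaporate and use crude
Reagents that add atoms: oxalyl chloride, O=C(Cl)C(Cl)=O
Why: Acid chloride formation through the Vilsmeier-type chloroiminium catalyst under neutral conditions that leave the aryl benzyl ether intact.

Step 15
Reactants: 20 the (R)-(Z)-alkenyl sulfoxide; 25 the α-chloro acid chloride
Product: 28 (4S,5R)-3-chloro-3-(BnG-methyl)-4-(Ar′-methyl)-5-(p-tolylthio)dihydrofuran-2(3H)-one as C3 epimers, via chloroketene 26 (not isolated), via thionium carboxylate 27 (not isolated)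
Conditions: Et3N (3 equiv), CH2Cl2, 0 °C; 25 (2 equiv) added by syringe pump over 4 h; then rt
Reagents that add atoms: none
Why: Proposed new method: Et3N converts 25 into chloroketene 26, whose carbonyl carbon is attacked by the sulfinyl oxygen of 20; the O-acylated vinylsulfonium enolate undergoes a chair-like [3,3]-sigmatropic shift that forms the C3–C4 bond and cleaves S–O to give thionium carboxylate 27, and the carboxylate then closes on the thionium carbon to form the O1–C5 bond. The closest known reaction is the Marino lactonization of enantiopure alkenyl sulfoxides with dichloroketene, which is established for β-benzyl lactones; new is only the arylmethyl(chloro)ketene, whose α-chlorine keeps the ketene electrophilic and acidifies the α-position so that direct O-acylation by 25 followed by deprotonation reaches the same zwitterion. The lactone is the only ring closed, by 5-exo-trig attack of oxygen on the C=S+ carbon. C4 is controlled by the sulfur stereocentre: with the S–O bond perpendicular to the alkene, the tolyl group pseudo-equatorial and the lone pair eclipsing the (Z)-C=C bond, the ketene carbon reaches one alkene face only, which for the (R)-sulfoxide corresponds to the (4R) centre of the target; C5 follows by suprafacial delivery (tolylthio cis to the C4 substituent) and C3 forms as an epimer mixture, both being erased in step 16. The step needs O-acylation of the sulfoxide to outrun ketene dimerization and the (Z)-geometry to survive, which slow addition of 25, the absence of any free OH or NH group in 20 and the weak amine base should secure.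

Step 16
Reactants: 28 the chloro(tolylthio) lactone
Product: 30 (3R,4R)-3-(BnG-methyl)-4-(Ar′-methyl)dihydrofuran-2(3H)-one, via C3-epimer mixture 29 (not isolated)
Conditions: Raney Ni (W-2, deactivated in acetone), EtOH/THF, rt; filter; then DBU, toluene, 80 °C
Reagents that add atoms: none
Why: Raney nickel hydrogenolyses the C5–S bond of the O,S-acetal and the activated tertiary C3–Cl bond (hydrodesulfurization and hydrodehalogenation), and DBU then equilibrates the new C3–H centre through the lactone enolate to the thermodynamically favoured 3,4-trans isomer, so C3 is set by relay from C4.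

Step 17
Reactants: 30 the trans-lactone acetonide
Product: 31 (3R,4R)-3-(BnG-methyl)-4-{4-(benzyloxy)-3-[(1R,2S)-1-(BnG)-1,3-dihydroxypropan-2-yl]-5-methoxybenzyl}dihydrofuran-2(3H)-one
Conditions: AcOH/THF/H2O (3:1:1), 40 °C
Reagents that add atoms: none
Why: Mild aqueous acid hydrolysis of the acetonide; water as the nucleophile avoids benzylic ether formation, and the lactone, the benzyl ethers and both lactone stereocentres are inert to dilute acetic acid.

Step 18
Reactants: 31 the diol
Product: 32 (3R,4R)-3-(BnG-methyl)-4-{4-(benzyloxy)-3-[(2S)-1-(BnG)-3-hydroxy-1-oxopropan-2-yl]-5-methoxybenzyl}dihydrofuran-2(3H)-one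
Conditions: activated MnO2 (excess), CH2Cl2, rt
Reagents that add atoms: none
Why: Activated MnO2 oxidizes benzylic alcohols far faster than saturated primary alcohols and is not basic in solution, which should leave the CH(CH2OH) centre, now α to the ketone, untouched (chemoselective benzylic oxidation).

Step 19
Reactants: 32 the tris-benzyl ether ketone
Product: 33 (3R,4R)-4-{4-hydroxy-3-[(2S)-3-hydroxy-1-(4-hydroxy-3-methoxyphenyl)-1-oxopropan-2-yl]-5-methoxybenzyl}-3-(4-hydroxy-3-methoxybenzyl)dihydrofuran-2(3H)-one (target)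
Conditions: H2 (1 atm), 10% Pd/C, EtOAc, rt, stopped at complete debenzylation
Reagents that add atoms: none
Why: Hydrogenolysis of the three aryl benzyl ethers under neutral conditions; the electron-rich aryl ketone is reduced much more slowly, and no acid or base is present that could epimerize the α-centre or close the ortho-hydroxy ketone to a benzofuran.

**Compound list**

1 | methyl (4-hydroxy-3-methoxyphenyl)acetate | COC(=O)Cc1ccc(O)c(OC)c1 | starting material
2 | methyl [4-(allyloxy)-3-methoxyphenyl]acetate | COC(=O)Cc1ccc(OCC=C)c(OC)c1 | intermediate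
3 | methyl (3-allyl-4-hydroxy-5-methoxyphenyl)acetate | COC(=O)Cc1cc(CC=C)c(O)c(OC)c1 | intermediate
4 | methyl [3-allyl-4-(benzyloxy)-5-methoxyphenyl]acetate | COC(=O)Cc1cc(CC=C)c(OCc2ccccc2)c(OC)c1 | intermediate
5 | methyl [4-(benzyloxy)-3-methoxy-5-(2-oxoethyl)phenyl]acetate | COC(=O)Cc1cc(CC=O)c(OCc2ccccc2)c(OC)c1 | intermediate (not isolated)
6 | [2-(benzyloxy)-3-methoxy-5-(2-methoxy-2-oxoethyl)phenyl]acetic acid | COC(=O)Cc1cc(CC(=O)O)c(OCc2ccccc2)c(OC)c1 | intermediate
7 | (R)-4-benzyl-1,3-oxazolidin-2-one | O=C1OC[C@@H](Cc2ccccc2)N1 | starting material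
8 | mixed anhydride of 6 with pivalic acid | COC(=O)Cc1cc(CC(=O)OC(=O)C(C)(C)C)c(OCc2ccccc2)c(OC)c1 | intermediate (not isolated)
9 | methyl [4-(benzyloxy)-3-methoxy-5-{2-[(4R)-4-benzyl-2-oxo-1,3-oxazolidin-3-yl]-2-oxoethyl}phenyl]acetate | COC(=O)Cc1cc(CC(=O)N2C(=O)OC[C@H]2Cc2ccccc2)c(OCc2ccccc2)c(OC)c1 | intermediate
10 | 4-(benzyloxy)-3-methoxybenzaldehyde | O=Cc1ccc(OCc2ccccc2)c(OC)c1 | starting material
11 | (Z)-di-n-butylboron enolate of 9 | CCCCB(CCCC)O/C(=C\c1cc(CC(=O)OC)cc(OC)c1OCc1ccccc1)N1C(=O)OC[C@H]1Cc1ccccc1 | intermediate (not isolated)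
12 | (4R)-4-benzyl-3-{(2R,3R)-2-[2-(benzyloxy)-3-methoxy-5-(2-methoxy-2-oxoethyl)phenyl]-3-[4-(benzyloxy)-3-methoxyphenyl]-3-hydroxypropanoyl}-1,3-oxazolidin-2-one | O=C1OC[C@@H](Cc2ccccc2)N1C(=O)[C@H](c1cc(CC(=O)OC)cc(OC)c1OCc1ccccc1)[C@@H](O)c1ccc(OCc2ccccc2)c(OC)c1 | intermediate
13 | (1R,2S)-2-[2-(benzyloxy)-5-(2-hydroxyethyl)-3-methoxyphenyl]-1-[4-(benzyloxy)-3-methoxyphenyl]propane-1,3-diol | OC[C@H](c1cc(CCO)cc(OC)c1OCc1ccccc1)[C@@H](O)c1ccc(OCc2ccccc2)c(OC)c1 | intermediate
14 | 2-{4-(benzyloxy)-3-[(4R,5S)-4-(4-benzyloxy-3-methoxyphenyl)-2,2-dimethyl-1,3-dioxan-5-yl]-5-methoxyphenyl}ethanol | CC1(C)OC[C@H](c2cc(CCO)cc(OC)c2OCc2ccccc2)[C@H](c2ccc(OCc3ccccc3)c(OC)c2)O1 | intermediate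
15 | {4-(benzyloxy)-3-[(4R,5S)-4-(4-benzyloxy-3-methoxyphenyl)-2,2-dimethyl-1,3-dioxan-5-yl]-5-methoxyphenyl}acetaldehyde | CC1(C)OC[C@H](c2cc(CC=O)cc(OC)c2OCc2ccccc2)[C@H](c2ccc(OCc3ccccc3)c(OC)c2)O1 | intermediate (not isolated)
16 | (4R,5S)-5-[2-(benzyloxy)-3-methoxy-5-(prop-2-yn-1-yl)phenyl]-4-[4-(benzyloxy)-3-methoxyphenyl]-2,2-dimethyl-1,3-dioxane | CC1(C)OC[C@H](c2cc(CC#C)cc(OC)c2OCc2ccccc2)[C@H](c2ccc(OCc3ccccc3)c(OC)c2)O1 | intermediate
17 | (1R,2S,5R)-(−)-menthyl (S)-p-toluenesulfinate | C[C@@H]1CC[C@H]([C@@H](C1)O[S@](=O)c1ccc(C)cc1)C(C)C | starting material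
18 | alkynylmagnesium bromide of 16 | CC1(C)OC[C@H](c2cc(CC#C[Mg]Br)cc(OC)c2OCc2ccccc2)[C@H](c2ccc(OCc3ccccc3)c(OC)c2)O1 | intermediate (not isolated)
19 | alkynyl sulfoxide: 16 carrying (S)-p-tolylsulfinyl on the alkyne terminus | CC1(C)OC[C@H](c2cc(CC#C[S@@](=O)c3ccc(C)cc3)cc(OC)c2OCc2ccccc2)[C@H](c2ccc(OCc3ccccc3)c(OC)c2)O1 | intermediate
20 | (Z)-alkenyl sulfoxide: (4R,5S)-5-{2-(benzyloxy)-3-methoxy-5-[(Z)-3-((R)-p-tolylsulfinyl)prop-2-en-1-yl]phenyl}-4-[4-(benzyloxy)-3-methoxyphenyl]-2,2-dimethyl-1,3-dioxane | CC1(C)OC[C@H](c2cc(C/C=C\[S@@](=O)c3ccc(C)cc3)cc(OC)c2OCc2ccccc2)[C@H](c2ccc(OCc3ccccc3)c(OC)c2)O1 | intermediate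
21 | 3-(4-hydroxy-3-methoxyphenyl)propanoic acid | O=C(O)CCc1ccc(O)c(OC)c1 | starting material
22 | 3-[4-(benzyloxy)-3-methoxyphenyl]propanoic acid | O=C(O)CCc1ccc(OCc2ccccc2)c(OC)c1 | intermediate
23 | dilithium enediolate of 22 | [Li+].[Li+].[O-]C([O-])=CCc1ccc(OCc2ccccc2)c(OC)c1 | intermediate (not isolated)
24 | (±)-3-[4-(benzyloxy)-3-methoxyphenyl]-2-chloropropanoic acid | O=C(O)C(Cl)Cc1ccc(OCc2ccccc2)c(OC)c1 | intermediate
25 | (±)-3-[4-(benzyloxy)-3-methoxyphenyl]-2-chloropropanoyl chloride | O=C(Cl)C(Cl)Cc1ccc(OCc2ccccc2)c(OC)c1 | intermediate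
26 | [4-(benzyloxy)-3-methoxybenzyl]chloroketene | O=C=C(Cl)Cc1ccc(OCc2ccccc2)c(OC)c1 | intermediate (not isolated)
27 | thionium carboxylate zwitterion formed by the [3,3] shift (C2 epimers) | [O-]C(=O)C(Cl)(Cc1ccc(OCc2ccccc2)c(OC)c1)[C@@H](Cc1cc(OC)c(OCc2ccccc2)c(c1)[C@H]1COC(C)(C)O[C@H]1c1ccc(OCc2ccccc2)c(OC)c1)C=[S+]c1ccc(C)cc1 | intermediate (not isolated)
28 | (4S,5R)-3-chloro-3-(BnG-methyl)-4-(Ar′-methyl)-5-(p-tolylthio)dihydrofuran-2(3H)-one, C3 epimers | O=C1O[C@H](Sc2ccc(C)cc2)[C@H](Cc2cc(OC)c(OCc3ccccc3)c(c2)[C@H]2COC(C)(C)O[C@H]2c2ccc(OCc3ccccc3)c(OC)c2)C1(Cl)Cc1ccc(OCc2ccccc2)c(OC)c1 | intermediate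
29 | (4R)-3-(BnG-methyl)-4-(Ar′-methyl)dihydrofuran-2(3H)-one, C3 epimers | O=C1OC[C@H](Cc2cc(OC)c(OCc3ccccc3)c(c2)[C@H]2COC(C)(C)O[C@H]2c2ccc(OCc3ccccc3)c(OC)c2)C1Cc1ccc(OCc2ccccc2)c(OC)c1 | intermediate (not isolated)
30 | (3R,4R)-3-(BnG-methyl)-4-(Ar′-methyl)dihydrofuran-2(3H)-one | O=C1OC[C@H](Cc2cc(OC)c(OCc3ccccc3)c(c2)[C@H]2COC(C)(C)O[C@H]2c2ccc(OCc3ccccc3)c(OC)c2)[C@H]1Cc1ccc(OCc2ccccc2)c(OC)c1 | intermediate
31 | (3R,4R)-lactone diol with (1R,2S)-1,3-dihydroxy-1-(BnG)propan-2-yl arm | O=C1OC[C@H](Cc2cc(OC)c(OCc3ccccc3)c(c2)[C@@H](CO)[C@@H](O)c2ccc(OCc3ccccc3)c(OC)c2)[C@H]1Cc1ccc(OCc2ccccc2)c(OC)c1 | intermediate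
32 | (3R,4R)-lactone ketone with (2S)-1-(BnG)-3-hydroxy-1-oxopropan-2-yl arm, tris-benzyl ether of the target | O=C1OC[C@H](Cc2cc(OC)c(OCc3ccccc3)c(c2)[C@@H](CO)C(=O)c2ccc(OCc3ccccc3)c(OC)c2)[C@H]1Cc1ccc(OCc2ccccc2)c(OC)c1 | intermediate
33 | (3R,4R)-4-{4-hydroxy-3-[(2S)-3-hydroxy-1-(4-hydroxy-3-methoxyphenyl)-1-oxopropan-2-yl]-5-methoxybenzyl}-3-(4-hydroxy-3-methoxybenzyl)dihydrofuran-2(3H)-one | O=C1OC[C@H](Cc2cc(OC)c(O)c(c2)[C@@H](CO)C(=O)c2ccc(O)c(OC)c2)[C@H]1Cc1ccc(O)c(OC)c1 | target

**Step count**
Total: 19 steps. Longest linear sequence: 16 steps (steps 1–11, then 15–19); steps 12–14 form the three-step side branch that joins at step 15.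

**Steps most likely to fail, with fallbacks**

Step 15 (Proposed new method). The arylmethyl(chloro)ketene may dimerize before the sulfinyl oxygen attacks it, chloride may intercept the thionium ion in a Pummerer-type pathway, or chirality transfer may be eroded. The fallback uses only known chemistry and sets out from 20. Dichloroketene generated from trichloroacetyl chloride and Zn–Cu couple in refluxing Et2O should give, by the established lactonization, the (4S,5R)-3,3-dichloro-4-(Ar′-methyl)-5-(p-tolylthio) lactone F1. Raney nickel should then remove both chlorines and the sulfur to give the (R)-4-(Ar′-methyl)dihydrofuran-2(3H)-one F2. Deprotonation of F2 with LiHMDS in THF at −78 °C and alkylation with commercial 4-(benzyloxy)-3-methoxybenzyl bromide, which enters anti to the C4 substituent, should return the route at 30.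

Step 16. Hydrogenolysis on nickel may also cleave aryl benzyl ethers, C–Cl cleavage may be incomplete, and the cis-to-trans equilibration may stall. The fallback sets out from 28 and separates the events with different reagents. Zinc dust in AcOH/THF should dechlorinate through the zinc enolate to the 3-(BnG-methyl)-4-(Ar′-methyl)-5-(p-tolylthio) lactone F3. Bu3SnH with AIBN in toluene at 100 °C should then cleave the C–S bond of the O,S-acetal by a radical chain, and equilibration with DBU as before should rejoin the route at 30.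

Step 18. Oxidation of the hindered benzylic alcohol may be slow, the primary alcohol may be attacked in competition, and the basic oxide surface may cause epimerization or retro-aldol loss of formaldehyde. The fallback sets out from 31 and differentiates the two hydroxyl groups with a protecting group. TBSCl and imidazole in DMF at 0 °C should silylate only the primary alcohol to give the mono-silyl ether F4. Pyridine-buffered Dess–Martin oxidation should give the silyl-protected ketone F5. HF·pyridine in THF/pyridine at 0 °C, a mildly acidic buffered desilylation, should return the route at 32.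

Further compounds
F1 | step 15 | (4S,5R)-3,3-dichloro-4-(Ar′-methyl)-5-(p-tolylthio)dihydrofuran-2(3H)-one | O=C1O[C@H](Sc2ccc(C)cc2)[C@H](Cc2cc(OC)c(OCc3ccccc3)c(c2)[C@H]2COC(C)(C)O[C@H]2c2ccc(OCc3ccccc3)c(OC)c2)C1(Cl)Cl
F2 | step 15 | (R)-4-(Ar′-methyl)dihydrofuran-2(3H)-one | O=C1OC[C@H](Cc2cc(OC)c(OCc3ccccc3)c(c2)[C@H]2COC(C)(C)O[C@H]2c2ccc(OCc3ccccc3)c(OC)c2)C1
F3 | step 16 | (4R,5R)-3-(BnG-methyl)-4-(Ar′-methyl)-5-(p-tolylthio)dihydrofuran-2(3H)-one, C3 epimers | O=C1O[C@H](Sc2ccc(C)cc2)[C@H](Cc2cc(OC)c(OCc3ccccc3)c(c2)[C@H]2COC(C)(C)O[C@H]2c2ccc(OCc3ccccc3)c(OC)c2)C1Cc1ccc(OCc2ccccc2)c(OC)c1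
F4 | step 18 | primary TBS ether of diol 31 | O=C1OC[C@H](Cc2cc(OC)c(OCc3ccccc3)c(c2)[C@@H](CO[Si](C)(C)C(C)(C)C)[C@@H](O)c2ccc(OCc3ccccc3)c(OC)c2)[C@H]1Cc1ccc(OCc2ccccc2)c(OC)c1
F5 | step 18 | primary TBS ether of ketone 32 | O=C1OC[C@H](Cc2cc(OC)c(OCc3ccccc3)c(c2)[C@@H](CO[Si](C)(C)C(C)(C)C)C(=O)c2ccc(OCc3ccccc3)c(OC)c2)[C@H]1Cc1ccc(OCc2ccccc2)c(OC)c1
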